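**Strategy**

The 6-carboxy-2-pyrone (ring O1', C2'–C6', CH2 on C4') is treated as a 4-alkylcatechol (alkyl on Ar-C1, hydroxyls on Ar-C3 and Ar-C4) cut between Ar-C4 and Ar-C5: Ar-C4 is the carboxyl carbon, Ar-C3 with its oxygen is C6'–O1', and Ar-C5 is C2'. A single enzymatic extradiol oxygenation of the catechol ring, followed by spontaneous hemiacetal closure, thus turns a benzene ring into the pyran ring and forms O1'–C2' with all ring carbons in place. The precursor is the catechol obtained by removing one methyl group from natural arctigenin, which supplies both lactone stereocentres and the inert dimethoxybenzyl ring; lactol oxidation then gives the target.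

Key step: step 2

Assumption: commercial (−)-arctigenin is the natural (3R,4R)-trans enantiomer, the configuration the target SMILES encodes at both lactone carbons, so no stereocentre has to be created; Ar-C numbers refer to the benzylic ring that is cleaved, primed numbers to the pyran/pyrone ring.

**Route**

Step 1
Reactants: 1 (−)-arctigenin [(3R,4R)-4-(3,4-dimethoxybenzyl)-3-(4-hydroxy-3-methoxybenzyl)dihydrofuran-2(3H)-one]
Product: 3 catechol lignan [(3R,4R)-3-(3,4-dihydroxybenzyl)-4-(3,4-dimethoxybenzyl)dihydrofuran-2(3H)-one], via ortho-quinone 2 (not isolated)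
Conditions: IBX (1.2 equiv), THF–DMSO, 0 °C to rt, dark; then aq Na2S2O4, rt
Reagents that add atoms: 2-iodoxybenzoic acid (IBX), O=C1OI(=O)(O)c2ccccc12 (its oxygen replaces the methoxy oxygen on Ar-C3)
Why: Oxidative demethylation of 2-methoxyphenols by IBX is a known reaction of guaiacyl lignans: the phenol binds the pentavalent iodine, oxygen is delivered to the neighbouring methoxy-bearing Ar-C3, methanol is expelled to give ortho-quinone 2, and dithionite reduces 2 to the catechol in the same pot, while the phenol-free dimethoxyphenyl ring, the lactone and its two stereocentres should stay untouched under these neutral conditions.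

Step 2
Reactants: 3 catechol lignan; 4 dioxygen
Product: 7 lactol 4-{[(3R,4R)-4-(3,4-dimethoxybenzyl)-2-oxotetrahydrofuran-3-yl]methyl}-2-hydroxy-2H-pyran-6-carboxylic acid (both anomers at C2'), via enzyme-bound oxepine-2,3-dione 5 (not isolated), via ring-opened semialdehyde 6 (not isolated)
Conditions: extradiol catechol 4,5-dioxygenase (non-haem enzyme, divalent iron; DOPA 4,5-dioxygenase or protocatechuate 4,5-dioxygenase homologue chosen by screening), FeSO4 (0.1 mM), sodium ascorbate, air, phosphate buffer pH 7.5, 5% DMSO, 25 °C; then pH 3, EtOAc extraction, crude used at once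
Reagents that add atoms: dioxygen (compound 4), O=O
Why: Proposed new method: the catechol ring of 3 should chelate the active-site ferrous ion as its monoanion, O2 adds to give an iron-bound alkylperoxide at Ar-C4, and a Criegee rearrangement shifts the Ar-C4–Ar-C5 bond onto oxygen to give the seven-membered lactone 5, which the iron-bound hydroxide opens to 6; the closest known reaction type is the enzymatic 4,5-extradiol cleavage of 3,4-dihydroxyphenylalanine and of protocatechuate, whose ring-opened products close to the same kind of lactol on the way to pyrone acids. After keto–enol equilibration at the α-keto-acid end of 6, the enol oxygen on Ar-C3 adds to the aldehyde carbon Ar-C5 in a 6-exo-trig hemiacetalisation that forms O1'–C2' and the pyran ring. The only new stereocentre, the lactol carbon C2', is uncontrolled and is removed in step 3, while the two lactone centres are remote and should be stable at pH 7.5. Chemoselectivity is inherent, since only the ring with two free hydroxyls can bind iron; regioselectivity for the distal Ar-C4–Ar-C5 bond over the proximal Ar-C2–Ar-C3 bond and over intradiol Ar-C3–Ar-C4 cleavage is imposed by a distal-cleaving enzyme family and is helped by the bulky benzylic substituent lying next to the proximal bond. Acceptance of so large and lipophilic a substrate is unproven, so homologues and active-site variants are to be screened.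

Step 3
Reactants: 7 lactol (crude, both anomers)
Product: 8 target 4-{[(3R,4R)-4-(3,4-dimethoxybenzyl)-2-oxotetrahydrofuran-3-yl]methyl}-2-oxo-2H-pyran-6-carboxylic acid
Conditions: TEMPO (0.2 equiv), PhI(OAc)2 (1.2 equiv), MeCN–H2O, 0 °C to rt
Reagents that add atoms: none
Why: Oxoammonium oxidation (TEMPO/PhI(OAc)2) of a lactol to a lactone is a standard transformation: hydride abstraction from the allylic hemiacetal carbon C2' should give the conjugated 2-pyrone, and the free carboxylic acid, the electron-rich dimethoxyarene, the butyrolactone and its stereocentres are tolerated under these mild conditions.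

**Compound list**

1 | (−)-arctigenin, (3R,4R)-4-(3,4-dimethoxybenzyl)-3-(4-hydroxy-3-methoxybenzyl)dihydrofuran-2(3H)-one | COc1ccc(C[C@H]2COC(=O)[C@@H]2Cc2ccc(O)c(OC)c2)cc1OC | starting material
2 | ortho-quinone, (3R,4R)-4-(3,4-dimethoxybenzyl)-3-[(3,4-dioxocyclohexa-1,5-dien-1-yl)methyl]dihydrofuran-2(3H)-one | COc1ccc(C[C@H]2COC(=O)[C@@H]2CC2=CC(=O)C(=O)C=C2)cc1OC | intermediate (not isolated)
3 | catechol lignan, (3R,4R)-3-(3,4-dihydroxybenzyl)-4-(3,4-dimethoxybenzyl)dihydrofuran-2(3H)-one | COc1ccc(C[C@H]2COC(=O)[C@@H]2Cc2ccc(O)c(O)c2)cc1OC | intermediate
4 | dioxygen | O=O | starting material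
5 | enzyme-bound lactone, 5-{[(3R,4R)-4-(3,4-dimethoxybenzyl)-2-oxotetrahydrofuran-3-yl]methyl}oxepine-2,3-dione | COc1ccc(C[C@H]2COC(=O)[C@@H]2CC2=CC(=O)C(=O)OC=C2)cc1OC | intermediate (not isolated)
6 | ring-opened semialdehyde, 4-{[(3R,4R)-4-(3,4-dimethoxybenzyl)-2-oxotetrahydrofuran-3-yl]methyl}-2-hydroxy-6-oxohexa-2,4-dienoic acid (double-bond isomers equilibrate through the 2-oxo tautomer) | COc1ccc(C[C@H]2COC(=O)[C@@H]2CC(C=C(O)C(=O)O)=CC=O)cc1OC | intermediate (not isolated)
7 | lactol, 4-{[(3R,4R)-4-(3,4-dimethoxybenzyl)-2-oxotetrahydrofuran-3-yl]methyl}-2-hydroxy-2H-pyran-6-carboxylic acid, both anomers at C2' | COc1ccc(C[C@H]2COC(=O)[C@@H]2CC2=CC(O)OC(C(=O)O)=C2)cc1OC | intermediate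
8 | 4-{[(3R,4R)-4-(3,4-dimethoxybenzyl)-2-oxotetrahydrofuran-3-yl]methyl}-2-oxo-2H-pyran-6-carboxylic acid | COc1ccc(C[C@H]2COC(=O)[C@@H]2Cc2cc(C(=O)O)oc(=O)c2)cc1OC | target

**Count**

Total steps: 3. Longest linear sequence: 3 steps (1 → 3 → 7 → 8).

**Steps most likely to fail**

1. Step 2, the labelled key step. What may go wrong: the bulky, lipophilic lignan is not bound productively in the active site, so there is no turnover. Alternatively the ring is opened at the proximal Ar-C2–Ar-C3 or the intradiol Ar-C3–Ar-C4 bond, or the ferrous centre is oxidised and the enzyme is inactivated after few turnovers. The fallback uses known reaction types and fixes the bond to be cut by the substrate, not by a protein; it sets out from arctigenin 1 and comes back to the route at target 8. Teuber oxidation of 1 with (KSO3)2NO (2.2 equiv, aq KH2PO4, acetone, 0 °C) should oxygenate the only free ortho position, Ar-C5, and give the methoxy-ortho-quinone F1 with the methoxy group retained. Baeyer–Villiger-type insertion of oxygen between the two adjacent carbonyls with mCPBA (CH2Cl2, 0 °C) should give the muconic anhydride F2, necessarily by Ar-C4–Ar-C5 cleavage. Hydrolysis in wet THF should open F2 to the 2-methoxy-cis,cis-muconic acid F3, and TFA at rt should add the Ar-C5 carboxyl to the enol-ether carbon Ar-C3 and expel methanol, closing the 2-pyrone directly at the final oxidation level, so step 3 is bypassed as well. The known types relied on are ortho-quinone formation from para-substituted phenols with nitrosodisulfonate, peracid cleavage of ortho-quinones to muconic anhydrides, and acid closure of 2-oxy-substituted muconic acids to 2-pyrone-6-carboxylic acids.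

2. Step 3. What may go wrong: the lactol equilibrates with its open-chain enal and α-keto-acid tautomers during acidification, extraction and concentration and is lost by condensation, or the oxoammonium ion attacks the dienol ether instead of the hemiacetal C–H. The fallback sets out from lactol 7 while it is still in the buffered medium of step 2 and comes back at target 8, without isolation of 7. An NADP+-dependent hemiacetal dehydrogenase of the type that oxidises the ring-closed form of 4-carboxy-2-hydroxymuconate semialdehyde, catalytic NADP+ and a water-forming NADPH oxidase for cofactor recycling are added to the dioxygenase reaction, so that 7 is dehydrogenated as it forms. No compound outside the list arises (F0).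

3. Step 1. What may go wrong: oxygen is transferred from iodine to the unsubstituted ortho carbon Ar-C5 instead of the methoxy-bearing Ar-C3, giving a methoxy-quinone in place of demethylation, or ortho-quinone 2 condenses before it is reduced. The fallback avoids oxidation altogether; it sets out from arctigenin 1 and comes back at catechol 3. AlCl3 (3 equiv) and pyridine in CH2Cl2 at reflux should form an aluminium phenoxide at the free hydroxyl, which chelates the neighbouring methoxy oxygen and lets chloride remove its methyl group. The 3,4-dimethoxyphenyl ring has no phenoxide anchor and should react much more slowly. No compound outside the list arises (F0).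

**Further compounds**

F1 | step 2 | (3R,4R)-4-(3,4-dimethoxybenzyl)-3-[(5-methoxy-3,4-dioxocyclohexa-1,5-dien-1-yl)methyl]dihydrofuran-2(3H)-one | COc1ccc(C[C@H]2COC(=O)[C@@H]2CC2=CC(=O)C(=O)C(OC)=C2)cc1OC
F2 | step 2 | 5-{[(3R,4R)-4-(3,4-dimethoxybenzyl)-2-oxotetrahydrofuran-3-yl]methyl}-3-methoxyoxepine-2,7-dione | COc1ccc(C[C@H]2COC(=O)[C@@H]2CC2=CC(=O)OC(=O)C(OC)=C2)cc1OC
F3 | step 2 | (2E,4Z)-4-{[(3R,4R)-4-(3,4-dimethoxybenzyl)-2-oxotetrahydrofuran-3-yl]methyl}-2-methoxyhexa-2,4-dienedioic acid | COc1ccc(C[C@H]2COC(=O)[C@@H]2C/C(=C/C(=O)O)/C=C(/OC)C(=O)O)cc1OC
F0 | step 3 | none | none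
F0 | step 1 | none | none
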